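**Retrosynthetic overview**
- The strategy rests on ring B, the 2,4-disubstituted furan (O1, C2 carrying the furan-3-ylmethyl group, C3, C4 carrying the propyl chain, C5). It is cut at C3–C4 into a vinyl carbinol (C2 with C3) and a 2-substituted acrolein acetal (C4 with C5) joined through O1; ring-closing metathesis and loss of methanol rebuild it.
- The E-trisubstituted alkene of the chain comes from a B-alkyl Suzuki coupling of iodoalkene 18 (methylalumination of alkyne 16) with the 9-BBN adduct of alkene 22; 22 derives from the (R)-Roche ester, which supplies the only stereocentre.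
- Ring C (tetronate) is closed at C3–C4 by Dieckmann condensation of the (2E)-enol propanoate 31, made by olefination of aldehyde 26 so that the (E)-ylidene geometry is fixed before ring closure; O-sulfation is last.
- Ring order: ring A is bought (furan-3-ylacetic acid), ring B forms in step 9, ring C in step 23.

Key step: step 9

Assumption: the target is drawn as the free hydrogen sulfate, a strong acid next to two acid-sensitive furans, so it is released from its salt only in the last operation and handled cold and dilute.

**Route**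

Step 1
Reactants: 1 furan-3-ylacetic acid
Product: 2 2-(furan-3-yl)ethanol
Conditions: LiAlH4, THF, 0 °C → rt
Reagents that add atoms: none
Why: Hydride reduction of the carboxylic acid to the primary alcohol, which the furan ring tolerates.

Step 2
Reactants: 2 2-(furan-3-yl)ethanol
Product: 3 furan-3-ylacetaldehyde
Conditions: Dess–Martin periodinane, NaHCO3, CH2Cl2, 0 °C; used crude at once
Reagents that add atoms: none
Why: Buffered Dess–Martin oxidation stops at the aldehyde and avoids the acid and heat that would condense this enolisable arylacetaldehyde.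

Step 3
Reactants: 3 furan-3-ylacetaldehyde; 4 vinylmagnesium bromide
Product: 5 1-(furan-3-yl)but-3-en-2-ol (racemic)
Conditions: THF, −78 → −20 °C; aq. NH4Cl
Reagents that add atoms: none
Why: Grignard 1,2-addition gives the secondary allylic alcohol as a racemate, which suffices because this centre is erased in step 9.

Step 4
Reactants: 6 pentane-1,5-diol
Product: 7 5-[(tert-butyldiphenylsilyl)oxy]pentan-1-ol
Conditions: t-BuPh2SiCl, imidazole, DMF, 0 °C (diol in threefold excess)
Reagents that add atoms: tert-butyl(chloro)diphenylsilane, CC(C)(C)[Si](Cl)(c1ccccc1)c1ccccc1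
Why: Statistical monosilylation of the symmetric diol, the diphenylsilyl ether being chosen because it should survive the acidic steps 7 to 9.

Step 5
Reactants: 7 5-[(tert-butyldiphenylsilyl)oxy]pentan-1-ol
Product: 8 5-[(tert-butyldiphenylsilyl)oxy]pentanal
Conditions: TEMPO (10 mol%), PhI(OAc)2, CH2Cl2, rt
Reagents that add atoms: none
Why: TEMPO-catalysed oxidation with PhI(OAc)2 takes the primary alcohol to the aldehyde without over-oxidation.

Step 6
Reactants: 8 5-[(tert-butyldiphenylsilyl)oxy]pentanal
Product: 9 5-[(tert-butyldiphenylsilyl)oxy]-2-methylidenepentanal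
Conditions: 37% aq. CH2O, pyrrolidine (10 mol%), EtCO2H (10 mol%), i-PrOH, 45 °C
Reagents that add atoms: formaldehyde, C=O
Why: Amine-catalysed α-methylenation (Mannich condensation with formaldehyde, then loss of the amine) installs the 2-methylidene group at the only enolisable position.

Step 7
Reactants: 9 5-[(tert-butyldiphenylsilyl)oxy]-2-methylidenepentanal
Product: 10 tert-butyl[(5,5-dimethoxy-4-methylidenepentyl)oxy]diphenylsilane
Conditions: HC(OMe)3, MeOH, NH4NO3 (cat.), rt
Reagents that add atoms: trimethyl orthoformate, COC(OC)OC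
Why: Acid-catalysed acetalisation with the orthoformate as water scavenger, 1,2-addition at the aldehyde of a 2-alkylacrolein being faster than conjugate addition of methanol.

Step 8
Reactants: 5 1-(furan-3-yl)but-3-en-2-ol; 10 tert-butyl[(5,5-dimethoxy-4-methylidenepentyl)oxy]diphenylsilane
Product: 11 tert-butyl{[5-{[1-(furan-3-yl)but-3-en-2-yl]oxy}-5-methoxy-4-methylidenepentyl]oxy}diphenylsilane (mixed methyl acetal, diastereomer mixture)
Conditions: pyridinium p-toluenesulfonate (5 mol%), toluene, 5 Å molecular sieves, 45 °C (10 in 2.5-fold excess, recovered)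
Reagents that add atoms: none
Why: Acid-catalysed transacetalisation through the conjugated oxocarbenium ion exchanges one methoxy group for the allylic alcohol, excess 10 and removal of methanol steering the equilibrium to the mono-exchanged acetal, whose two uncontrolled centres are irrelevant.

Step 9
Reactants: 11 mixed methyl acetal
Product: 13 tert-butyl{3-[5-(furan-3-ylmethyl)furan-3-yl]propoxy}diphenylsilane, via methoxydihydrofuran 12 (not isolated)
Conditions: second-generation Grubbs catalyst RuCl2(H2IMes)(PCy3)(=CHPh) (5 mol%), CH2Cl2, 40 °C; then pyridinium p-toluenesulfonate (20 mol%), rt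
Reagents that add atoms: none
Why: The ruthenium benzylidene exchanges first with the monosubstituted vinyl group of 11, the new alkylidene adds intramolecularly to the 1,1-disubstituted alkene, and cycloreversion of the ruthenacyclobutane expels ethene and leaves the C3–C4 double bond of 2-methoxy-2,5-dihydrofuran 12. The closest known reaction type is ring-closing metathesis of allyl acetal dienes followed by acid aromatisation to furans, which accepts a 1,1-disubstituted partner. Ring B closes as a five-membered ring by alkene metathesis at carbon–carbon, both alkene carbons ending inside the ring, and not by C–O bond formation. No stereocentre is created: the pyridinium acid ionises the acetal methoxy group to the oxocarbenium ion and loss of the proton at the carbon bearing the furylmethyl group aromatises, which erases both centres of the diastereomer mixture. The step needs regiocontrol of the furan substitution and chemoselectivity among the alkenes; the 2,4-pattern is fixed by the constitution of the acetal, initiation goes to the less substituted vinyl group, and aromatic ring A and the silyl ether are inert to the carbene and to the mild acid.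

Step 10
Reactants: 13 tert-butyl{3-[5-(furan-3-ylmethyl)furan-3-yl]propoxy}diphenylsilane
Product: 14 3-[5-(furan-3-ylmethyl)furan-3-yl]propan-1-ol
Conditions: Bu4NF, THF, 0 °C → rt
Reagents that add atoms: none
Why: Fluoride cleaves the Si–O bond under near-neutral conditions that both furans tolerate.

Step 11
Reactants: 14 3-[5-(furan-3-ylmethyl)furan-3-yl]propan-1-ol
Product: 15 2-(furan-3-ylmethyl)-4-(3-iodopropyl)furan
Conditions: PPh3, I2, imidazole (premixed), CH2Cl2, 0 °C
Reagents that add atoms: iodine, II
Why: Appel-type iodination through the alkoxyphosphonium iodide converts the primary alcohol into the iodide by SN2 displacement without free acid or free iodine.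

Step 12
Reactants: 15 2-(furan-3-ylmethyl)-4-(3-iodopropyl)furan
Product: 16 2-(furan-3-ylmethyl)-4-(pent-4-yn-1-yl)furan
Conditions: HC≡CLi·H2NCH2CH2NH2, DMSO, 15 °C → rt
Reagents that add atoms: lithium acetylide (ethylenediamine complex), [Li]C#C
Why: SN2 alkylation of lithium acetylide by the unhindered primary iodide adds the two alkyne carbons.

Step 13
Reactants: 16 2-(furan-3-ylmethyl)-4-(pent-4-yn-1-yl)furan
Product: 18 2-(furan-3-ylmethyl)-4-[(4E)-5-iodo-4-methylpent-4-en-1-yl]furan, via alkenylalane 17 (not isolated)
Conditions: Me3Al, Cp2ZrCl2 (30 mol%), CH2Cl2, 0 °C → rt; then I2, THF, −30 °C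
Reagents that add atoms: trimethylaluminium, C[Al](C)C; iodine, II
Why: Zirconium-catalysed methylalumination (Negishi carboalumination) adds methyl and aluminium syn across the terminal alkyne with methyl at the internal carbon, and iodinolysis of the C–Al bond with retention gives the (E)-iodoalkene.

Step 14
Reactants: 19 methyl (2R)-3-hydroxy-2-methylpropanoate ((R)-Roche ester)
Product: 20 methyl (2R)-3-[(tert-butyldimethylsilyl)oxy]-2-methylpropanoate
Conditions: t-BuMe2SiCl, imidazole, CH2Cl2, rt
Reagents that add atoms: tert-butyl(chloro)dimethylsilane, CC(C)(C)[Si](C)(C)Cl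
Why: Imidazole-promoted O-silylation protects the primary alcohol without touching the α-stereocentre.

Step 15
Reactants: 20 methyl (2R)-3-[(tert-butyldimethylsilyl)oxy]-2-methylpropanoate
Product: 21 (2R)-3-[(tert-butyldimethylsilyl)oxy]-2-methylpropanal
Conditions: i-Bu2AlH, CH2Cl2, −78 °C; aq. potassium sodium tartrate
Reagents that add atoms: none
Why: Partial reduction of the ester at −78 °C stops at the tetrahedral aluminium hemiacetal until work-up, giving the aldehyde with the α-centre intact.

Step 16
Reactants: 21 (2R)-3-[(tert-butyldimethylsilyl)oxy]-2-methylpropanal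
Product: 22 tert-butyldimethyl{[(2S)-2-methylbut-3-en-1-yl]oxy}silane
Conditions: Ph3PCH3Br, KN(SiMe3)2, THF, 0 °C; then 21, −78 → 0 °C
Reagents that add atoms: methyltriphenylphosphonium bromide, C[P+](c1ccccc1)(c1ccccc1)c1ccccc1.[Br-]
Why: Wittig methylenation with the non-stabilised ylide at low temperature is faster than α-epimerisation, so the centre is carried over (its descriptor changes to S by priority only).

Step 17
Reactants: 22 tert-butyldimethyl{[(2S)-2-methylbut-3-en-1-yl]oxy}silane; 18 2-(furan-3-ylmethyl)-4-[(4E)-5-iodo-4-methylpent-4-en-1-yl]furan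
Product: 24 tert-butyl({(2S,5E)-9-[5-(furan-3-ylmethyl)furan-3-yl]-2,6-dimethylnon-5-en-1-yl}oxy)dimethylsilane, via B-alkyl-9-BBN 23 (not isolated)
Conditions: 9-BBN, THF, rt (22 in slight excess); then 18, Pd(dppf)Cl2 (5 mol%), AsPh3, Cs2CO3, DMF/H2O, rt
Reagents that add atoms: 9-borabicyclo[3.3.1]nonane, B1C2CCCC1CCC2 (its atoms stay in intermediate 23 only)
Why: Anti-Markovnikov hydroboration of the terminal alkene followed by B-alkyl Suzuki–Miyaura coupling forms the sp3–sp2 bond with retention of the E geometry, the stereocentre lying one carbon away from the reacting position.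

Step 18
Reactants: 24 silyl ether
Product: 25 (2S,5E)-9-[5-(furan-3-ylmethyl)furan-3-yl]-2,6-dimethylnon-5-en-1-ol
Conditions: Bu4NF, THF, 0 °C → rt
Reagents that add atoms: none
Why: Fluoride desilylation frees the primary alcohol without affecting furans or the alkene.

Step 19
Reactants: 25 (2S,5E)-9-[5-(furan-3-ylmethyl)furan-3-yl]-2,6-dimethylnon-5-en-1-ol
Product: 26 (2S,5E)-9-[5-(furan-3-ylmethyl)furan-3-yl]-2,6-dimethylnon-5-enal
Conditions: Dess–Martin periodinane, NaHCO3, CH2Cl2, 0 °C; used directly
Reagents that add atoms: none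
Why: Buffered Dess–Martin oxidation gives the α-methyl aldehyde without epimerisation and leaves the furans and the trisubstituted alkene untouched.

Step 20
Reactants: 27 ethyl 2-(diphenoxyphosphoryl)acetate
Product: 28 ethyl 2-diazo-2-(diphenoxyphosphoryl)acetate
Conditions: 4-AcNHC6H4SO2N3, DBU, MeCN, 0 °C → rt
Reagents that add atoms: 4-acetamidobenzenesulfonyl azide, CC(=O)Nc1ccc(cc1)S(=O)(=O)N=[N+]=[N-]
Why: Regitz diazo transfer to the doubly activated methylene group.

Step 21
Reactants: 28 ethyl 2-diazo-2-(diphenoxyphosphoryl)acetate; 29 propanoic acid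
Product: 30 ethyl 2-(diphenoxyphosphoryl)-2-(propanoyloxy)acetate (racemic)
Conditions: Rh2(OAc)4 (1 mol%), toluene, 80 °C
Reagents that add atoms: none
Why: Dirhodium-carbenoid O–H insertion into the carboxylic acid gives the α-acyloxy phosphonate directly, avoiding a free α-hydroxy phosphonate that could rearrange to a phosphate.

Step 22
Reactants: 26 (2S,5E)-9-[5-(furan-3-ylmethyl)furan-3-yl]-2,6-dimethylnon-5-enal; 30 ethyl 2-(diphenoxyphosphoryl)-2-(propanoyloxy)acetate
Product: 31 ethyl (2E,4S,7E)-11-[5-(furan-3-ylmethyl)furan-3-yl]-4,8-dimethyl-2-(propanoyloxy)undeca-2,7-dienoate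
Conditions: NaH, THF, 0 °C; then 26, −78 → −20 °C
Reagents that add atoms: none
Why: Proposed new method: the sodium carbanion of diaryl phosphonate 30 adds to aldehyde 26 and, because the electron-poor P(OPh)2 group makes closure and collapse of the oxaphosphetane faster than retro-addition, the kinetically preferred adduct (aldehyde substituent anti to phosphorus and syn to the ester) goes on to the alkene with C4 cis to the ester carbon and trans to the acyloxy oxygen, that is the (2E)-enol ester, while the α-centre of 26 should survive because the stabilised carbanion is only weakly basic at −78 °C; the closest known reaction types are the Ando olefination with α-alkyl and α-bromo diaryl phosphonoacetates, which gives the ester-cis alkene, and the Horner–Wadsworth–Emmons olefination with dialkyl α-acyloxy phosphonoacetates, which gives 2-acyloxyacrylates without this geometric control.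

Step 23
Reactants: 31 (2E)-enol propanoate
Product: 32 (5E)-5-{(2S,5E)-9-[5-(furan-3-ylmethyl)furan-3-yl]-2,6-dimethylnon-5-en-1-ylidene}-4-hydroxy-3-methylfuran-2(5H)-one
Conditions: LiN(SiMe3)2 (2.5 equiv), THF, −78 → −30 °C; then cold dilute HCl to pH 3
Reagents that add atoms: none
Why: Dieckmann condensation of a 2-acyloxyacrylate, a known route to 5-ylidene tetronic acids, in which the propanoyl enolate attacks the adjacent ethyl ester 5-exo-trig to form C3–C4 of ring C and the product is stored as its unreactive tetronate anion, so the C5=C1′ geometry from step 22 and the C2′ centre (its C–H held in the alkene plane by allylic strain and hence poorly acidic) should be carried through.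

Step 24
Reactants: 32 (5E)-tetronic acid
Product: 34 (5E)-5-{(2S,5E)-9-[5-(furan-3-ylmethyl)furan-3-yl]-2,6-dimethylnon-5-en-1-ylidene}-3-methyl-4-(sulfooxy)furan-2(5H)-one (target), via pyridinium sulfate 33 (not isolated)
Conditions: SO3·pyridine (3 equiv), pyridine, 0 °C → rt; then sulfonic acid resin (H+ form), MeOH/H2O, 0 °C
Reagents that add atoms: sulfur trioxide–pyridine complex, [O-]S(=O)(=O)[n+]1ccccc1
Why: O-Sulfation of the acidic enol oxygen at C4 by the sulfur trioxide–amine complex should be much faster than C-sulfonation of the neutral furans at or below room temperature, and cold cation exchange then releases the hydrogen sulfate from its pyridinium salt.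

**Compound list**
1 | furan-3-ylacetic acid | OC(=O)Cc1ccoc1 | starting material
2 | 2-(furan-3-yl)ethanol | OCCc1ccoc1 | intermediate
3 | furan-3-ylacetaldehyde | O=CCc1ccoc1 | intermediate
4 | vinylmagnesium bromide | C=C[Mg]Br | starting material
5 | 1-(furan-3-yl)but-3-en-2-ol (racemic) | C=CC(O)Cc1ccoc1 | intermediate
6 | pentane-1,5-diol | OCCCCCO | starting material
7 | 5-[(tert-butyldiphenylsilyl)oxy]pentan-1-ol | OCCCCCO[Si](c1ccccc1)(c1ccccc1)C(C)(C)C | intermediate
8 | 5-[(tert-butyldiphenylsilyl)oxy]pentanal | O=CCCCCO[Si](c1ccccc1)(c1ccccc1)C(C)(C)C | intermediate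
9 | 5-[(tert-butyldiphenylsilyl)oxy]-2-methylidenepentanal | O=CC(=C)CCCO[Si](c1ccccc1)(c1ccccc1)C(C)(C)C | intermediate
10 | tert-butyl[(5,5-dimethoxy-4-methylidenepentyl)oxy]diphenylsilane | COC(OC)C(=C)CCCO[Si](c1ccccc1)(c1ccccc1)C(C)(C)C | intermediate
11 | tert-butyl{[5-{[1-(furan-3-yl)but-3-en-2-yl]oxy}-5-methoxy-4-methylidenepentyl]oxy}diphenylsilane (diastereomer mixture) | C=CC(Cc1ccoc1)OC(OC)C(=C)CCCO[Si](c1ccccc1)(c1ccccc1)C(C)(C)C | intermediate
12 | tert-butyl{3-[5-(furan-3-ylmethyl)-2-methoxy-2,5-dihydrofuran-3-yl]propoxy}diphenylsilane (diastereomer mixture, not isolated) | COC1OC(Cc2ccoc2)C=C1CCCO[Si](c1ccccc1)(c1ccccc1)C(C)(C)C | intermediate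
13 | tert-butyl{3-[5-(furan-3-ylmethyl)furan-3-yl]propoxy}diphenylsilane | CC(C)(C)[Si](c1ccccc1)(c1ccccc1)OCCCc1coc(Cc2ccoc2)c1 | intermediate
14 | 3-[5-(furan-3-ylmethyl)furan-3-yl]propan-1-ol | OCCCc1coc(Cc2ccoc2)c1 | intermediate
15 | 2-(furan-3-ylmethyl)-4-(3-iodopropyl)furan | ICCCc1coc(Cc2ccoc2)c1 | intermediate
16 | 2-(furan-3-ylmethyl)-4-(pent-4-yn-1-yl)furan | C#CCCCc1coc(Cc2ccoc2)c1 | intermediate
17 | dimethyl{(1E)-5-[5-(furan-3-ylmethyl)furan-3-yl]-2-methylpent-1-en-1-yl}alane (not isolated) | C[Al](C)/C=C(\C)CCCc1coc(Cc2ccoc2)c1 | intermediate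
18 | 2-(furan-3-ylmethyl)-4-[(4E)-5-iodo-4-methylpent-4-en-1-yl]furan | I/C=C(\C)CCCc1coc(Cc2ccoc2)c1 | intermediate
19 | methyl (2R)-3-hydroxy-2-methylpropanoate | COC(=O)[C@H](C)CO | starting material
20 | methyl (2R)-3-[(tert-butyldimethylsilyl)oxy]-2-methylpropanoate | COC(=O)[C@H](C)CO[Si](C)(C)C(C)(C)C | intermediate
21 | (2R)-3-[(tert-butyldimethylsilyl)oxy]-2-methylpropanal | O=C[C@H](C)CO[Si](C)(C)C(C)(C)C | intermediate
22 | tert-butyldimethyl{[(2S)-2-methylbut-3-en-1-yl]oxy}silane | C=C[C@H](C)CO[Si](C)(C)C(C)(C)C | intermediate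
23 | 9-[(3S)-4-[(tert-butyldimethylsilyl)oxy]-3-methylbutyl]-9-borabicyclo[3.3.1]nonane (not isolated) | CC(C)(C)[Si](C)(C)OC[C@@H](C)CCB1C2CCCC1CCC2 | intermediate
24 | tert-butyl({(2S,5E)-9-[5-(furan-3-ylmethyl)furan-3-yl]-2,6-dimethylnon-5-en-1-yl}oxy)dimethylsilane | CC(C)(C)[Si](C)(C)OC[C@@H](C)CC/C=C(\C)CCCc1coc(Cc2ccoc2)c1 | intermediate
25 | (2S,5E)-9-[5-(furan-3-ylmethyl)furan-3-yl]-2,6-dimethylnon-5-en-1-ol | OC[C@@H](C)CC/C=C(\C)CCCc1coc(Cc2ccoc2)c1 | intermediate
26 | (2S,5E)-9-[5-(furan-3-ylmethyl)furan-3-yl]-2,6-dimethylnon-5-enal | O=C[C@@H](C)CC/C=C(\C)CCCc1coc(Cc2ccoc2)c1 | intermediate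
27 | ethyl 2-(diphenoxyphosphoryl)acetate | CCOC(=O)CP(=O)(Oc1ccccc1)Oc1ccccc1 | starting material
28 | ethyl 2-diazo-2-(diphenoxyphosphoryl)acetate | CCOC(=O)C(=[N+]=[N-])P(=O)(Oc1ccccc1)Oc1ccccc1 | intermediate
29 | propanoic acid | CCC(=O)O | starting material
30 | ethyl 2-(diphenoxyphosphoryl)-2-(propanoyloxy)acetate (racemic) | CCC(=O)OC(C(=O)OCC)P(=O)(Oc1ccccc1)Oc1ccccc1 | intermediate
31 | ethyl (2E,4S,7E)-11-[5-(furan-3-ylmethyl)furan-3-yl]-4,8-dimethyl-2-(propanoyloxy)undeca-2,7-dienoate | CCOC(=O)/C(OC(=O)CC)=C\[C@@H](C)CC/C=C(\C)CCCc1coc(Cc2ccoc2)c1 | intermediate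
32 | (5E)-5-{(2S,5E)-9-[5-(furan-3-ylmethyl)furan-3-yl]-2,6-dimethylnon-5-en-1-ylidene}-4-hydroxy-3-methylfuran-2(5H)-one | CC1=C(O)/C(=C\[C@@H](C)CC/C=C(\C)CCCc2coc(Cc3ccoc3)c2)OC1=O | intermediate
33 | pyridinium salt of the target sulfate (not isolated) | CC1=C(OS(=O)(=O)[O-])/C(=C\[C@@H](C)CC/C=C(\C)CCCc2coc(Cc3ccoc3)c2)OC1=O.c1cc[nH+]cc1 | intermediate
34 | (5E)-5-{(2S,5E)-9-[5-(furan-3-ylmethyl)furan-3-yl]-2,6-dimethylnon-5-en-1-ylidene}-3-methyl-4-(sulfooxy)furan-2(5H)-one | CC1=C(OS(=O)(=O)O)/C(=C\[C@@H](C)CC/C=C(\C)CCCc2coc(Cc3ccoc3)c2)OC1=O | target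

**Step count and risks**
Total step count: 24. Longest linear sequence: 16 steps (steps 4–13, 17–19 and 22–24, from pentane-1,5-diol).

Steps most likely to fail:

1. Step 22 (Proposed new method). The addition may become reversible, so that the enol ester with C4 trans to the ester carbon forms instead; the α-centre of the aldehyde may also epimerise under base. Fallback by known chemistry, setting out from 26 and coming back at 32 (it replaces steps 22 and 23, and so also covers enolate fragmentation or isomerisation in the Dieckmann step). Aldehyde 26 would be added at −78 °C to the C5 lithium anion (LiN(i-Pr)2, THF) of 4-methoxy-3-methylfuran-2(5H)-one F1, giving the aldol adducts F2 as a mixture at C-5 and C-1′. The like-configured pair (5R,1′R and 5S,1′S) is separated by chromatography and dehydrated under Mitsunobu conditions (PPh3, diethyl azodicarboxylate, THF); this anti elimination, known for γ-(1-hydroxyalkyl)butenolides, places the chain cis to C4 and gives the (5E)-ylidene methyl tetronate F3. O-Demethylation with NaSCH2CH2CH3 in DMF at rt then returns tetronic acid 32.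

2. Step 24. Electrophilic sulfonation at the free α-positions of the furans may compete with O-sulfation, and the material may degrade when the salt is protonated. Fallback setting out from 32 and coming back at 34: the tetronate of 32 (Et3N, 4-(dimethylamino)pyridine, THF, 0 °C) would be O-sulfonylated with 2,2,2-trichloroethyl chlorosulfate to the neutral sulfate diester F4, which can be purified on silica. Zinc dust and ammonium formate in methanol then remove the trichloroethyl group reductively to the ammonium sulfate salt F5, which is passed through the acid resin as in step 24 to give 34.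

3. Step 8. The exchange may run on to the doubly exchanged acetal, and the conjugated oxocarbenium ion may be trapped at its terminal carbon or by conjugate addition. Fallback setting out from 10 (with 5) and coming back at 11: acetal 10 would first be converted with Et3SiOSO2CF3 and 2,4,6-trimethylpyridine (CH2Cl2, 0 °C) into the N-(α-methoxyalkyl)pyridinium triflate F6. Alcohol 5 is then added to displace the pyridine, giving 11 under non-equilibrating, near-neutral conditions with one equivalent of each partner.

**Further compounds**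
F1 | step 22 | 4-methoxy-3-methylfuran-2(5H)-one | COC1=C(C)C(=O)OC1
F2 | step 22 | 5-{(2S,5E)-9-[5-(furan-3-ylmethyl)furan-3-yl]-1-hydroxy-2,6-dimethylnon-5-en-1-yl}-4-methoxy-3-methylfuran-2(5H)-one (mixture at C-5 and C-1′) | COC1=C(C)C(=O)OC1C(O)[C@@H](C)CC/C=C(\C)CCCc1coc(Cc2ccoc2)c1
F3 | step 22 | (5E)-5-{(2S,5E)-9-[5-(furan-3-ylmethyl)furan-3-yl]-2,6-dimethylnon-5-en-1-ylidene}-4-methoxy-3-methylfuran-2(5H)-one | CC1=C(OC)/C(=C\[C@@H](C)CC/C=C(\C)CCCc2coc(Cc3ccoc3)c2)OC1=O
F4 | step 24 | 2,2,2-trichloroethyl sulfate diester of 32 | CC1=C(OS(=O)(=O)OCC(Cl)(Cl)Cl)/C(=C\[C@@H](C)CC/C=C(\C)CCCc2coc(Cc3ccoc3)c2)OC1=O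
F5 | step 24 | ammonium salt of the target sulfate | CC1=C(OS(=O)(=O)[O-])/C(=C\[C@@H](C)CC/C=C(\C)CCCc2coc(Cc3ccoc3)c2)OC1=O.[NH4+]
F6 | step 8 | 1-{5-[(tert-butyldiphenylsilyl)oxy]-1-methoxy-2-methylidenepentyl}-2,4,6-trimethylpyridinium triflate | COC(C(=C)CCCO[Si](c1ccccc1)(c1ccccc1)C(C)(C)C)[n+]1c(C)cc(C)cc1C.[O-]S(=O)(=O)C(F)(F)F
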